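## Analysis of the target

The target is a depsidone. In the numbering of the dibenzo[b,e][1,4]dioxepin-11-one core, ring A (C1–C4, C4a, C11a) and ring B (C5a, C6–C9, C9a) are joined by the ether oxygen O5 (C4a–O–C5a) and by the ester C11(=O)–O10 (C11a–C11, O10–C9a), which close a seven-membered dioxepinone. Ring A carries 1-methyl, 3-methoxy and 4-hydroxy groups. Ring B is hexasubstituted, with 8-hydroxy and 9-methyl groups and a γ-lactone across C6 and C7 whose carbon on C6 is a lactol, CH(OH). That lactol carbon is the only stereocentre and is (R); there is no second centre to relate it to, and it can invert through ring–chain tautomerism to the formyl acid. The sensitive groups are this lactol, the aryl ester C11–O10 (opened by hydroxide or alkoxide) and the two free phenols. The hard points are the diaryl ether between two carbons that each have two ortho substituents, the placement of six different substituents on ring B, and the single enantiomer of a labile centre. The strategy rests on ring B: C9 bears a methyl between the oxygenated carbons C8 and C9a (a 2-methylresorcinol), and the other three carbons bear the aryloxy oxygen (C5a), a formyl-level carbon (C6) and a carboxyl carbon (C7). This is the pattern of a dihydroresorcylate made from an α-aryloxy ethyl enone (C9a, C5a, C6, the lactol carbon, C9 and its methyl) and a malonate (C7, C8 and the lactone carbonyl).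

## Retrosynthetic reasoning

**20 to 19.** The lactol O–H and the C4 phenol O–H are traced back to two benzylic ethers in 19, a 1-phenylethyl acetal and a benzyl ether. Cleavage occurs at the benzylic carbons of the protecting groups, outside the stereocentre, so the (R) configuration of 19 passes unchanged into 20. One neutral reductive step frees both groups; it has to spare the benzylic C–O bonds at the lactol carbon itself.

**19 to 18, and 18 to 16 and 17.** Both C–O bonds of the acetal carbon are cut, the ring bond to the lactone oxygen and the exocyclic bond to the auxiliary. This leads to a formyl group on C6 and a methyl ester on C7 in depsidone 16, and to alcohol 17. The cut is made here because the hemiacetal of the formyl group can close directly onto the neighbouring ester, so no separate ester hydrolysis is needed in the presence of the aryl ester. The acetal forms as two epimers (18); they are diastereomers, and the acetal carbon can be equilibrated by acid, so crystallisation can in principle funnel the material into 19.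

**16 to 15.** The aryl ester bond C11–O10 is cut. It is the base-labile bond of the skeleton and is therefore made after every basic step. Since O5 already holds the two rings together, the forward closure is intramolecular, and only the hydroxyl on C9a can reach the acid.

**15 to 14.** The ring A acid and the C6 aldehyde are masked as a tert-butyl ester and a dimethyl acetal. Both survive alkoxide and the oxidant of the aromatisation, and both fall to one acid treatment that leaves the C7 methyl ester in place.

**14 to 13.** The aromatic unsaturation of ring B is removed, which puts hydrogens back on C5a and C6 and gives a cyclohexane-1,3-dione. A saturated ring can be assembled by carbonyl chemistry with each substituent placed by the reaction itself; the forward step is a single dehydrogenation.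

**13 to 10 and 11.** Ring B is cut at C6–C7 and C8–C9. These are the two bonds that a malonate makes with an enone: conjugate addition at the β-carbon (C6) and Claisen acylation of the ethyl-ketone α-carbon (C9). No other pair of cuts yields two such simple, unambiguous partners. The forward step must achieve 1,4-addition to an enone that carries an electron-donating oxygen on its α-carbon.

**10 to 7 and 8.** The C5a=C6 double bond is cut by a retro-aldol condensation. The aldehyde 8 brings the future lactol carbon at the correct oxidation level, and the more acidic, aryloxy-bearing methylene of 7 directs the condensation.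

**7 to 5 and 6.** The bond O5–C5a is cut while C5a is still an sp3 carbon. The hindered "diaryl ether" is thus made by SN2 alkylation of a phenol with bromo ketone 6, and no aryl–oxygen coupling between two crowded rings is required.

**5 to 1.** Ring A is bought as aldehyde 1, a catalogue compound. The steps needed are removal of two methyl ethers, benzylation of the outer hydroxyl, oxidation of the aldehyde and tert-butyl ester formation. The tert-butyl ester is chosen because it resists attack by the enolates formed later.

## Alternatives that were turned down

**Alternative 1:** The disconnection is the aryl ether bond O5–C5a, cut last, which leads to depside A2 in which the rings are held only by the ester. In the forward key step a cytochrome P450 depsidone synthase would dehydrogenate A2 and join the ring A hydroxyl next to the ester carbonyl to the one unsubstituted ring B carbon, giving depsidone A1.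
- For: it follows the biosynthesis, needs no protecting groups, makes the ester by simple acylation, and the single open position of ring B leaves no regiochemical choice.
- Against: A1 lacks the lactol hydroxyl. A late, enantioselective oxidation of the phthalide CH2 would be needed beside two benzylic methyls and free phenols. Acceptance of a phthalide-bearing depside by the enzyme, and the supply of a membrane-bound enzyme with its redox partner, are open questions.
- Comparison: this route is clearly stronger in step count and atom economy. The chosen route offers instead ordinary bench chemistry for every bond, and it brings the lactol carbon in at the aldehyde level from the outset, so no C–H oxidation is needed at the stereocentre.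

**Alternative 2:** The disconnection cuts ring A at the two C–C bonds flanking the ether-bearing and ester-bearing carbons. In the forward key step pyrone A4 and the aryloxy propiolate A5 undergo thermal [4+2] addition and decarboxylative cycloreversion to give the diaryl ether benzoate A3.
- For: it is convergent, the push–pull polarisation of A5 matches that of A4 so the regiochemistry is plausible, and ring A arises with the ether already in place.
- Against: A5 already contains the complete hexasubstituted ring B and the resolved acetal, so the two hardest problems must be solved before the key step. An alkynyl ether of a doubly ortho-substituted phenol is difficult to make and hydrolytically fragile. The temperatures of pyrone cycloadditions endanger the acetal centre and the silyl groups, and the lactonisation and deprotections still follow.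
- Comparison: it is stronger in convergence. The chosen route instead builds the harder ring (B) from acyclic pieces and buys the easier ring (A), and it needs no sensitive alkyne.

**Alternative 3:** The disconnection cuts the lactone acyl–O and O–CH bonds, leading to the depsidone-fused benzocyclobutenone A7. In the forward key step a peracid adds to the strained ketone and the benzyloxy-bearing carbon migrates to oxygen with retention, expanding the four-membered ring to the benzyloxyphthalide of A6.
- For: it is the only alternative that sets the stereocentre by a stereospecific reaction, strain release drives it, and the enolate of A7 would be antiaromatic, which protects the α-centre against racemisation.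
- Against: an enantioenriched A7 on a fully substituted depsidone is harder to reach than the target itself. Migration of the aryl carbon instead of the alkoxy carbon, and oxidation of the electron-rich rings by the peracid, are plausible. Three hydrogenolyses remain at the end, one of them at the acetal.
- Comparison: it is stronger in how the configuration is set, by transfer and not by selection. The chosen route instead takes all ring B carbons from simple reagents and fixes the configuration by crystallisation of an equilibrating acetal, which needs no pre-made chiral building block beyond alcohol 17.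

Key step: step 7

Assumption: the free lactol can racemise by ring–chain tautomerism. It is assumed that 20 holds its configuration as a solid and in cold, neutral, aprotic solution, so the centre is fixed as a mixed acetal and liberated only in the last step.

Shorthand: ArO = 2-(benzyloxy)-6-(tert-butoxycarbonyl)-3-methoxy-5-methylphenoxy (ring A with its ether oxygen O5).

## Steps

Step 1
Reactants: 1 2,3,4-trimethoxy-6-methylbenzaldehyde
Product: 2 2,3-dihydroxy-4-methoxy-6-methylbenzaldehyde
Conditions: BCl3 (3 equiv), CH2Cl2, 0 °C to rt; H2O work-up
Reagents that add atoms: none
Why: Chelation-directed Lewis-acid ether cleavage: boron bound to the formyl oxygen cleaves the ortho methoxy group, and the resulting aryloxyborane delivers the reagent to the adjacent methoxy group. The 4-methoxy group has no such assistance and should remain, as in the known conversion of 2,3,4-trimethoxybenzaldehydes into 2,3-dihydroxy-4-methoxybenzaldehydes.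

Step 2
Reactants: 2 2,3-dihydroxy-4-methoxy-6-methylbenzaldehyde
Product: 3 3-(benzyloxy)-2-hydroxy-4-methoxy-6-methylbenzaldehyde
Conditions: NaH (2.1 equiv), DMSO, rt; BnBr (1.0 equiv); aq. HCl work-up
Reagents that add atoms: benzyl bromide, BrCc1ccccc1
Why: Williamson ether synthesis on the dianion: the 2-phenoxide is conjugated with the formyl group and chelated to sodium (a vinylogous carboxylate), so the 3-phenoxide is the more nucleophilic site and should take the single equivalent of benzyl bromide.

Step 3
Reactants: 3 3-(benzyloxy)-2-hydroxy-4-methoxy-6-methylbenzaldehyde
Product: 4 3-(benzyloxy)-2-hydroxy-4-methoxy-6-methylbenzoic acid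
Conditions: NaClO2, NaH2PO4, 2-methyl-2-butene (excess), t-BuOH/THF/H2O, 0 °C to rt
Reagents that add atoms: sodium chlorite, [Na+].[O-]Cl=O
Why: Pinnick (Lindgren) oxidation of the aldehyde by chlorous acid; the alkene scavenges hypochlorous acid and so protects the free ring position para to the phenol from chlorination.

Step 4
Reactants: 4 3-(benzyloxy)-2-hydroxy-4-methoxy-6-methylbenzoic acid
Product: 5 tert-butyl 3-(benzyloxy)-2-hydroxy-4-methoxy-6-methylbenzoate
Conditions: Me2NCH(Ot-Bu)2 (4 equiv), toluene, 80 °C
Reagents that add atoms: N,N-dimethylformamide di-tert-butyl acetal, CN(C)C(OC(C)(C)C)OC(C)(C)C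
Why: Esterification by tert-butyl transfer to the carboxylate from the protonated amide acetal; it is an O-alkylation of the acid, so the hindrance at the carbonyl carbon does not matter and the hydrogen-bonded phenol is left free.

Step 5
Reactants: 5 tert-butyl 3-(benzyloxy)-2-hydroxy-4-methoxy-6-methylbenzoate; 6 1-bromobutan-2-one
Product: 7 tert-butyl 3-(benzyloxy)-4-methoxy-6-methyl-2-(2-oxobutoxy)benzoate
Conditions: Cs2CO3 (1.5 equiv), DMF, rt
Reagents that add atoms: none
Why: Williamson ether synthesis: SN2 displacement of the activated α-bromo ketone by the caesium phenoxide forms the O5–C5a bond while C5a is an unhindered sp3 carbon. The tert-butyl ester with two ortho substituents resists the intramolecular acylation that a simpler salicylate would undergo.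

Step 6
Reactants: 7 tert-butyl 3-(benzyloxy)-4-methoxy-6-methyl-2-(2-oxobutoxy)benzoate; 8 2,2-dimethoxyacetaldehyde
Product: 10 tert-butyl 3-(benzyloxy)-2-{[(2Z)-1,1-dimethoxy-4-oxohex-2-en-3-yl]oxy}-4-methoxy-6-methylbenzoate, via β-hydroxy ketone 9 (not isolated)
Conditions: 8 (60 wt % in H2O, 1.5 equiv), NaOH (0.3 equiv), MeOH/THF, 0 to 40 °C
Reagents that add atoms: none
Why: Crossed aldol condensation (Claisen–Schmidt type) with a non-enolisable aldehyde: the aryloxy-bearing methylene of 7 is the more acidic α-position, aldol addition is reversible under hydroxide, and E1cB dehydration of 9 is fastest where the α-hydrogen lies between the carbonyl and the aryloxy group. The acetal-bearing carbon should end up anti to the propionyl group (Z), though either alkene geometry would serve in step 7.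

Step 7
Reactants: 10 tert-butyl 3-(benzyloxy)-2-{[(2Z)-1,1-dimethoxy-4-oxohex-2-en-3-yl]oxy}-4-methoxy-6-methylbenzoate; 11 dimethyl malonate
Product: 13 methyl 5-(ArO)-6-(dimethoxymethyl)-3-methyl-2,4-dioxocyclohexane-1-carboxylate (diastereomers and keto–enol tautomers), via Michael adduct 12 (not isolated)
Conditions: NaOMe (1.3 equiv), MeOH, 65 °C; then AcOH, 0 °C
Reagents that add atoms: none
Why: Methoxide generates the malonate anion, which adds 1,4 to the β-carbon of enone 10 (the acetal-bearing carbon) to give adduct 12 and form the C6–C7 bond. Proton transfer then equilibrates the enolates, and the enolate of the ethyl-ketone α-carbon attacks one malonate ester carbonyl in a 6-(enolendo)-exo-trig Claisen closure that forms C8–C9, closes ring B and expels methoxide. The closest known reaction type is the classical Michael–Claisen synthesis of cyclohexane-1,3-dione carboxylates (dihydroresorcylates) from enones and malonates, which is known with ethyl ketones to give 2-methyl diones. The sequence is pulled forward by deprotonation of the new 2-methyl-1,3-dione, so the reversible conjugate addition need not be favourable by itself. No stereocentre has to be controlled: the four new sp3 centres form as mixtures and are erased in step 8. The step needs 1,4- over 1,2-addition, which the soft stabilised nucleophile and the single β-carbon secure; ring closure from the ethyl α-carbon, the only enolate that reaches a malonate carbonyl through a six-membered transition state (the aryloxy-bearing α-carbon could only form a four-membered ring); and no attack of the aryloxy-bearing enolate on the ring A ester, which the tert-butyl group and the two ortho substituents disfavour. The aryloxy oxygen donates into the double bond and lowers the electrophilicity of the enone, which is why the risk of the route sits here.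

Step 8
Reactants: 13 methyl 5-(ArO)-6-(dimethoxymethyl)-3-methyl-2,4-dioxocyclohexane-1-carboxylate
Product: 14 methyl 5-(ArO)-6-(dimethoxymethyl)-2,4-dihydroxy-3-methylbenzoate
Conditions: DDQ (1.1 equiv), 1,4-dioxane, 80 °C
Reagents that add atoms: none
Why: Quinone dehydrogenation of an enolised cyclohexane-1,3-dione: hydride abstraction from C6 (allylic to the β-keto ester enol), proton loss from C5a and tautomerisation give the resorcinol, driven by aromatisation. Anhydrous conditions and one equivalent of oxidant should spare the benzyl ether, the acetal and the product phenols.

Step 9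
Reactants: 14 methyl 5-(ArO)-6-(dimethoxymethyl)-2,4-dihydroxy-3-methylbenzoate
Product: 15 3-(benzyloxy)-2-[2-formyl-4,6-dihydroxy-3-(methoxycarbonyl)-5-methylphenoxy]-4-methoxy-6-methylbenzoic acid
Conditions: TFA/CH2Cl2/H2O (10:10:1), 0 °C to rt
Reagents that add atoms: water, O
Why: Acidolysis of the tert-butyl ester (loss of the tert-butyl cation as the alkene) and acid hydrolysis of the dimethyl acetal in one operation; the methyl ester, the aryl ethers and the benzyl ether are stable to brief treatment. Any material in which the new formyl group has already closed onto the neighbouring ester converges again in step 11.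

Step 10
Reactants: 15 3-(benzyloxy)-2-[2-formyl-4,6-dihydroxy-3-(methoxycarbonyl)-5-methylphenoxy]-4-methoxy-6-methylbenzoic acid
Product: 16 methyl 4-(benzyloxy)-6-formyl-8-hydroxy-3-methoxy-1,9-dimethyl-11-oxo-11H-dibenzo[b,e][1,4]dioxepine-7-carboxylate
Conditions: DCC (1.2 equiv), CH2Cl2 (0.01 M), rt
Reagents that add atoms: none
Why: Carbodiimide-mediated lactonisation (intramolecular Steglich-type esterification), the standard closure of depsidone seco acids: only the hydroxyl ortho to the ether oxygen can reach the activated acid, so the seven-membered ring forms at C9a–O10. The other phenol, hydrogen-bonded to the methyl ester, cannot reach, and dilution suppresses intermolecular acylation.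

Step 11
Reactants: 16 methyl 4-(benzyloxy)-6-formyl-8-hydroxy-3-methoxy-1,9-dimethyl-11-oxo-11H-dibenzo[b,e][1,4]dioxepine-7-carboxylate; 17 1-phenylethanol (the enantiomer that delivers the (R)-acetal on crystallisation)
Product: 18 4-(benzyloxy)-8-hydroxy-3-methoxy-1,9-dimethyl depsidone with C6 and C7 bridged as –CH[O–CH(CH3)Ph]–O–C(=O)– (acetal carbon on C6, both epimers)
Conditions: 17 (3 equiv), CSA (0.1 equiv), 5 Å MS, toluene, 50 °C
Reagents that add atoms: none
Why: Acid-catalysed pseudo-ester formation: 17 adds to the formyl group and the hemiacetal hydroxyl closes 5-exo-trig onto the adjacent methyl ester with loss of methanol (taken up by the sieves), as in the known conversion of 2-formylbenzoates into 3-alkoxyphthalides. The new acetal carbon forms without control as both epimers, and the carbinol centre of 17 is not involved.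

Step 12
Reactants: 18 the acetal as a mixture of epimers
Product: 19 the (R)-acetal epimer: 4-(benzyloxy)-8-hydroxy-3-methoxy-1,9-dimethyl depsidone with C6 and C7 bridged as –(R)-CH[O–CH(CH3)Ph]–O–C(=O)–
Conditions: CSA (0.02 equiv), toluene/heptane, seeded, slow cooling 50 to 5 °C; filtration; mother liquor recycled
Reagents that add atoms: none
Why: Crystallisation-induced diastereomer transformation: the epimers are diastereomers of different solubility, and acid reversibly ionises the acetal carbon (acyloxy-stabilised oxocarbenium ion) so that the solution re-equilibrates while one epimer deposits, as known for menthyloxy butenolides and alkoxyphthalides. The (R) centre is selected by the crystal lattice of the acetal with the chosen auxiliary enantiomer and is fixed once the acid is removed.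

Step 13
Reactants: 19 the (R)-acetal epimer
Product: 20 the target: 4,8-dihydroxy-3-methoxy-1,9-dimethyl depsidone with C6 and C7 bridged as –(R)-CH(OH)–O–C(=O)– (lactol carbon on C6)
Conditions: H2 (1 atm), Pd/C (10 wt % Pd), EtOAc, rt
Reagents that add atoms: none
Why: Catalytic hydrogenolysis of benzylic C–O bonds: the benzyl ether and the 1-phenylethyl acetal are cleaved at their exocyclic benzylic carbons, as benzyl glycosides give free hemiacetals, so no bond to the lactol carbon is broken and its (R) configuration is retained. The benzylic C–O bonds on the fully substituted ring B are shielded from the catalyst surface, and the neutral aprotic medium avoids ring–chain epimerisation.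

## Compound list

1 | 2,3,4-trimethoxy-6-methylbenzaldehyde | COc1cc(C)c(C=O)c(OC)c1OC | starting material
2 | 2,3-dihydroxy-4-methoxy-6-methylbenzaldehyde | COc1cc(C)c(C=O)c(O)c1O | intermediate
3 | 3-(benzyloxy)-2-hydroxy-4-methoxy-6-methylbenzaldehyde | COc1cc(C)c(C=O)c(O)c1OCc1ccccc1 | intermediate
4 | 3-(benzyloxy)-2-hydroxy-4-methoxy-6-methylbenzoic acid | COc1cc(C)c(C(=O)O)c(O)c1OCc1ccccc1 | intermediate
5 | tert-butyl 3-(benzyloxy)-2-hydroxy-4-methoxy-6-methylbenzoate | COc1cc(C)c(C(=O)OC(C)(C)C)c(O)c1OCc1ccccc1 | intermediate
6 | 1-bromobutan-2-one | CCC(=O)CBr | starting material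
7 | tert-butyl 3-(benzyloxy)-4-methoxy-6-methyl-2-(2-oxobutoxy)benzoate | CCC(=O)COc1c(OCc2ccccc2)c(OC)cc(C)c1C(=O)OC(C)(C)C | intermediate
8 | 2,2-dimethoxyacetaldehyde | COC(OC)C=O | starting material
9 | tert-butyl 3-(benzyloxy)-2-[(2-hydroxy-1,1-dimethoxy-4-oxohexan-3-yl)oxy]-4-methoxy-6-methylbenzoate (aldol adduct, diastereomers) | CCC(=O)C(Oc1c(OCc2ccccc2)c(OC)cc(C)c1C(=O)OC(C)(C)C)C(O)C(OC)OC | intermediate (not isolated)
10 | tert-butyl 3-(benzyloxy)-2-{[(2Z)-1,1-dimethoxy-4-oxohex-2-en-3-yl]oxy}-4-methoxy-6-methylbenzoate | CCC(=O)/C(Oc1c(OCc2ccccc2)c(OC)cc(C)c1C(=O)OC(C)(C)C)=C/C(OC)OC | intermediate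
11 | dimethyl malonate | COC(=O)CC(=O)OC | starting material
12 | dimethyl 2-[2-(ArO)-1-(dimethoxymethyl)-3-oxopentyl]propanedioate (Michael adduct, diastereomers) | CCC(=O)C(Oc1c(OCc2ccccc2)c(OC)cc(C)c1C(=O)OC(C)(C)C)C(C(OC)OC)C(C(=O)OC)C(=O)OC | intermediate (not isolated)
13 | methyl 5-(ArO)-6-(dimethoxymethyl)-3-methyl-2,4-dioxocyclohexane-1-carboxylate (diastereomers and tautomers) | COC(=O)C1C(=O)C(C)C(=O)C(Oc2c(OCc3ccccc3)c(OC)cc(C)c2C(=O)OC(C)(C)C)C1C(OC)OC | intermediate
14 | methyl 5-(ArO)-6-(dimethoxymethyl)-2,4-dihydroxy-3-methylbenzoate | COC(=O)c1c(O)c(C)c(O)c(Oc2c(OCc3ccccc3)c(OC)cc(C)c2C(=O)OC(C)(C)C)c1C(OC)OC | intermediate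
15 | 3-(benzyloxy)-2-[2-formyl-4,6-dihydroxy-3-(methoxycarbonyl)-5-methylphenoxy]-4-methoxy-6-methylbenzoic acid | COC(=O)c1c(O)c(C)c(O)c(Oc2c(OCc3ccccc3)c(OC)cc(C)c2C(=O)O)c1C=O | intermediate
16 | methyl 4-(benzyloxy)-6-formyl-8-hydroxy-3-methoxy-1,9-dimethyl-11-oxo-11H-dibenzo[b,e][1,4]dioxepine-7-carboxylate | COC(=O)c1c(O)c(C)c2OC(=O)c3c(C)cc(OC)c(OCc4ccccc4)c3Oc2c1C=O | intermediate
17 | 1-phenylethanol (one enantiomer; the SMILES omit its stereocentre here and in its acetals) | CC(O)c1ccccc1 | starting material
18 | O4-benzyl depsidone 1-phenylethyl acetal, both epimers at the acetal carbon | COc1cc(C)c2c(c1OCc1ccccc1)Oc1c(c(C)c(O)c3c1C(OC(C)c1ccccc1)OC3=O)OC2=O | intermediate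
19 | O4-benzyl depsidone 1-phenylethyl acetal, (R) at the acetal carbon | COc1cc(C)c2c(c1OCc1ccccc1)Oc1c(c(C)c(O)c3c1[C@H](OC(C)c1ccccc1)OC3=O)OC2=O | intermediate
20 | target, (R)-lactol depsidone (CNP0211607.1) | COc1cc(C)c2c(c1O)Oc1c(c(C)c(O)c3c1[C@H](O)OC3=O)OC2=O | target

## Step count and least certain steps

Total: 13 steps. Longest linear sequence: 13 steps (1 to 20).

**Step 7 (key step).** The conjugate addition may be slow or may reverse, because the aryloxy oxygen donates into the enone and the β-carbon is hindered. The aryloxy-bearing enolate may also acylate itself on the ring A ester, or the sequence may stop before the Claisen closure. Fallback: the polarity of the conjugate addition is reversed. Knoevenagel condensation of 8 with 11 (piperidine/AcOH) would give dimethyl 2-(2,2-dimethoxyethylidene)propanedioate F1, a far stronger acceptor. Ketone 7, through its aryloxy-stabilised enolate (DBU, MeCN), would add to it to give the same adduct 12, which NaOMe in MeOH would close. The fallback sets out from 7 and comes back at 13.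

**Step 6.** Enolisation on the ethyl side, incomplete dehydration or retro-aldol cleavage would erode the enone. Fallback from 5: diazo transfer (4-acetamidobenzenesulfonyl azide, Et3N) to commercial diethyl (2-oxobutyl)phosphonate gives diethyl (1-diazo-2-oxobutyl)phosphonate F2. Rh2(OAc)4-catalysed O–H insertion of its carbenoid into phenol 5 gives tert-butyl 3-(benzyloxy)-2-{[1-(diethoxyphosphoryl)-2-oxobutyl]oxy}-4-methoxy-6-methylbenzoate F3. Horner–Wadsworth–Emmons olefination with 8 (K2CO3, THF/H2O) then fixes the double bond at the phosphonate carbon. The fallback comes back at 10.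

**Step 8.** The enolised dione may be a poor hydride donor, and the product, a phenol para to an aryloxy group, may be oxidised further. Fallback from 13: TMSOTf/Et3N would give the bis(trimethylsilyl) dienol ether F4, a true cyclohexa-1,3-diene that DDQ dehydrogenates at 0 °C to rt. The aromatic bis(trimethylsilyl) ether F5 so formed is desilylated with K2CO3 in MeOH. The fallback comes back at 14.

**Step 12.** Epimerisation may be slow, or the auxiliary may racemise by acid ionisation. The enantiomer of 17 to use is assigned by test runs from 16. The solubility order of the epimers is mirrored between the two enantiomers, so whichever delivers the crystalline (R)-acetal (F6, the test sample of 19) is taken. Hydrogenolysis as in step 13 brings this acetal to 20. If neither pair crystallises, the epimers of 18 are separated on silica and the unwanted one is re-equilibrated with acid.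

**Step 13.** Hydrogenolysis may go on to the benzylic C–O bonds at the lactol carbon, and the liberated lactol may epimerise on the catalyst. Fallback from 16, which avoids reduction at the end:
- BCl3 with pentamethylbenzene at −78 °C removes the benzyl ether and gives methyl 6-formyl-4,8-dihydroxy-3-methoxy-1,9-dimethyl-11-oxo-11H-dibenzo[b,e][1,4]dioxepine-7-carboxylate F7.
- Acetalisation with the appropriate 1-(2-nitrophenyl)ethanol enantiomer (CSA, sieves) and crystallisation give the (R)-acetal of 1-(2-nitrophenyl)ethanol F8. The nitro group also suppresses ionisation of the auxiliary.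
- Irradiation at 365 nm in neutral MeCN releases the lactol by the 2-nitrobenzyl mechanism without touching the acetal carbon. The fallback comes back at 20.

**Step 2.** Alkylation at the wrong phenoxide, or double alkylation, would lower the regiochemical purity. Fallback from 2: exhaustive benzylation (BnBr, K2CO3, DMF) gives 2,3-bis(benzyloxy)-4-methoxy-6-methylbenzaldehyde F9. MgBr2·OEt2 (toluene/Et2O, reflux) then removes only the benzyl group ortho to the formyl group by chelation. The fallback comes back at 3.

## Further compounds

F1 | step 7 | dimethyl 2-(2,2-dimethoxyethylidene)propanedioate | COC(OC)C=C(C(=O)OC)C(=O)OC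
F2 | step 6 | diethyl (1-diazo-2-oxobutyl)phosphonate | CCC(=O)C(=[N+]=[N-])P(=O)(OCC)OCC
F3 | step 6 | tert-butyl 3-(benzyloxy)-2-{[1-(diethoxyphosphoryl)-2-oxobutyl]oxy}-4-methoxy-6-methylbenzoate | CCC(=O)C(Oc1c(OCc2ccccc2)c(OC)cc(C)c1C(=O)OC(C)(C)C)P(=O)(OCC)OCC
F4 | step 8 | methyl 5-(ArO)-6-(dimethoxymethyl)-3-methyl-2,4-bis(trimethylsilyloxy)cyclohexa-1,3-diene-1-carboxylate | COC(=O)C1=C(O[Si](C)(C)C)C(C)=C(O[Si](C)(C)C)C(Oc2c(OCc3ccccc3)c(OC)cc(C)c2C(=O)OC(C)(C)C)C1C(OC)OC
F5 | step 8 | methyl 5-(ArO)-6-(dimethoxymethyl)-3-methyl-2,4-bis(trimethylsilyloxy)benzoate | COC(=O)c1c(O[Si](C)(C)C)c(C)c(O[Si](C)(C)C)c(Oc2c(OCc3ccccc3)c(OC)cc(C)c2C(=O)OC(C)(C)C)c1C(OC)OC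
F6 | step 12 | O4-benzyl depsidone 1-phenylethyl acetal, (R) at the acetal carbon (test sample of 19) | COc1cc(C)c2c(c1OCc1ccccc1)Oc1c(c(C)c(O)c3c1[C@H](OC(C)c1ccccc1)OC3=O)OC2=O
F7 | step 13 | methyl 6-formyl-4,8-dihydroxy-3-methoxy-1,9-dimethyl-11-oxo-11H-dibenzo[b,e][1,4]dioxepine-7-carboxylate | COC(=O)c1c(O)c(C)c2OC(=O)c3c(C)cc(OC)c(O)c3Oc2c1C=O
F8 | step 13 | depsidone 1-(2-nitrophenyl)ethyl acetal, (R) at the acetal carbon, free phenols (the SMILES omits the stereocentre of the auxiliary) | COc1cc(C)c2c(c1O)Oc1c(c(C)c(O)c3c1[C@H](OC(C)c1ccccc1[N+](=O)[O-])OC3=O)OC2=O
F9 | step 2 | 2,3-bis(benzyloxy)-4-methoxy-6-methylbenzaldehyde | COc1cc(C)c(C=O)c(OCc2ccccc2)c1OCc1ccccc1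
A1 | alternative 1 | depsidone phthalide lacking the lactol hydroxyl | COc1cc(C)c2c(c1O)Oc1c(c(C)c(O)c3c1COC3=O)OC2=O
A2 | alternative 1 | depside: 7-hydroxy-6-methyl-1-oxo-1,3-dihydroisobenzofuran-5-yl 2,3-dihydroxy-4-methoxy-6-methylbenzoate | COc1cc(C)c(C(=O)Oc2cc3COC(=O)c3c(O)c2C)c(O)c1O
A3 | alternative 2 | fully substituted diaryl ether 2-(trimethylsilyl)ethyl benzoate | C[Si](C)(C)CCOC(=O)c1c(C)cc(OC)c(OCc2ccccc2)c1Oc1c(O[Si](C)(C)C(C)(C)C)c(C)c(OCc2ccccc2)c2c1[C@H](OC(C)c1ccccc1)OC2=O
A4 | alternative 2 | 3-(benzyloxy)-4-methoxy-6-methyl-2H-pyran-2-one | Cc1cc(OC)c(OCc2ccccc2)c(=O)o1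
A5 | alternative 2 | 2-(trimethylsilyl)ethyl 3-(ring B aryloxy)prop-2-ynoate | C[Si](C)(C)CCOC(=O)C#COc1c(O[Si](C)(C)C(C)(C)C)c(C)c(OCc2ccccc2)c2c1[C@H](OC(C)c1ccccc1)OC2=O
A6 | alternative 3 | tribenzyl-protected target, (R) at the acetal carbon | COc1cc(C)c2c(c1OCc1ccccc1)Oc1c(c(C)c(OCc3ccccc3)c3c1[C@H](OCc1ccccc1)OC3=O)OC2=O
A7 | alternative 3 | depsidone-fused 2-(benzyloxy)benzocyclobutenone | COc1cc(C)c2c(c1OCc1ccccc1)Oc1c(c(C)c(OCc3ccccc3)c3c1[C@H](OCc1ccccc1)C3=O)OC2=O
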